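The cyclohexane (ring carbons C5–C10, elemane numbering: C10 quaternary, C9 CH2, C8 ester carbinol, C7, C6 carbinol, C5) is cut into a two-carbon piece C5–C10 and a four-carbon piece C6–C9. The 1,3-placed oxygens at C6 and C8 flanking C7 are the imprint of a 1,3-bis(silyloxy)diene, so a catalytic enantioselective Diels–Alder reaction with an (E)-β-methyl-β-alkynyl enone closes the ring and fixes the C10 quaternary centre, C5 and C6 in one operation. Its precursors are acyclic: a tris-silylated dienol ether of 2-(2-hydroxyethyl)-3-oxobutanal and a silyloxymethyl enynone, whose ketone later becomes the side-chain methylene on C5 and whose alkyne the C10 vinyl group.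

Key step: step 10

Remark: C4 is the side-chain carbon on C5 (C3 its methylene, C15 its CH2O), C11–C13 the chain on C7 (C12 carboxyl, C13 methylene); TBS = tert-butyldimethylsilyl, TBDPS = tert-butyldiphenylsilyl, TMS = trimethylsilyl, PMB = 4-methoxybenzyl.
Assumption: the (S)-configured catalyst of step 10 is taken to expose the Si face of C5 and C10 of the bound enone; should the sense prove opposite, its (R) enantiomer is used with no other change.

Step 1
Reactants: 1 methyl glycolate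
Product: 2 methyl 2-(TBDPS-oxy)acetate
Conditions: t-BuPh2SiCl, imidazole, DMF, 0 °C → rt
Reagents that add atoms: tert-butyl(chloro)diphenylsilane, CC(C)(C)[Si](Cl)(c1ccccc1)c1ccccc1
Why: Imidazole-promoted silylation of the primary alcohol gives a silyl ether that should survive to the last step; no stereocentre is formed.

Step 2
Reactants: 2 methyl 2-(TBDPS-oxy)acetate; 3 1-propynylmagnesium bromide
Product: 5 1-(TBDPS-oxy)pent-3-yn-2-one, via Weinreb amide 4 (not isolated)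
Conditions: MeNH(OMe)·HCl, i-PrMgCl, THF, −20 °C; then 3, 0 °C
Reagents that add atoms: none
Why: The chloromagnesium amide converts the ester into the Weinreb amide, whose chelated tetrahedral adduct with the alkynyl Grignard reagent collapses only on work-up, so the ynone should form without over-addition (Weinreb ketone synthesis).

Step 3
Reactants: 5 1-(TBDPS-oxy)pent-3-yn-2-one; 6 ethynyltrimethylsilane
Product: 7 (3E)-1-(TBDPS-oxy)-4-methyl-6-(trimethylsilyl)hex-3-en-5-yn-2-one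
Conditions: Pd(OAc)2 (3 mol%), tris(2,6-dimethoxyphenyl)phosphine (3 mol%), THF, rt
Reagents that add atoms: none
Why: Pd-catalysed cross-addition of the terminal alkyne C–H bond across the electron-poor internal alkyne (alkyne–alkyne coupling) is a syn addition, so the new alkynyl group lies trans to the acyl group and the methyl group cis to it, which is the E geometry the cycloaddition needs.

Step 4
Reactants: 8 5-hydroxypentan-2-one
Product: 9 5-(TBS-oxy)pentan-2-one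
Conditions: t-BuMe2SiCl, imidazole, CH2Cl2, rt
Reagents that add atoms: tert-butyl(chloro)dimethylsilane, CC(C)(C)[Si](C)(C)Cl
Why: Standard silyl ether formation on the open hydroxy ketone form.

Step 5
Reactants: 9 5-(TBS-oxy)pentan-2-one
Product: 10 (3Z)-5-(TBS-oxy)-2-(trimethylsilyloxy)pent-2-ene
Conditions: Me3SiCl, Et3N, DMF, 80 °C; fractional distillation
Reagents that add atoms: chlorotrimethylsilane, C[Si](C)(C)Cl
Why: Enol silylation under equilibrating conditions should give mainly the more substituted silyl enol ether, which fixes the later site of formylation; the minor terminal isomer is removed by distillation.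

Step 6
Reactants: 10 (3Z)-5-(TBS-oxy)-2-(trimethylsilyloxy)pent-2-ene
Product: 13 (3E)-5-(TBS-oxy)-3-[(TBS-oxy)methylidene]pentan-2-one, via lithium enolate 11 (not isolated), via lithium formyl enolate 12 (not isolated)
Conditions: MeLi, THF, 0 °C; CF3CH2OCHO, −78 °C; t-BuMe2SiOTf, −78 °C → rt
Reagents that add atoms: 2,2,2-trifluoroethyl formate, O=COCC(F)(F)F; tert-butyldimethylsilyl triflate, CC(C)(C)[Si](C)(C)OS(=O)(=O)C(F)(F)F
Why: MeLi cleaves the trimethylsilyl enol ether to the regiodefined lithium enolate, trifluoroethyl formate C-formylates it (crossed Claisen condensation) and O-silylation of the formyl enolate gives the vinylogous silyl ester, whose E isomer is the thermodynamically preferred one.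

Step 7
Reactants: 13 (3E)-5-(TBS-oxy)-3-[(TBS-oxy)methylidene]pentan-2-one
Product: 14 (1E)-1,3-bis(TBS-oxy)-2-[2-(TBS-oxy)ethyl]buta-1,3-diene
Conditions: t-BuMe2SiOTf, Et3N, Et2O, 0 °C
Reagents that add atoms: tert-butyldimethylsilyl triflate, CC(C)(C)[Si](C)(C)OS(=O)(=O)C(F)(F)F
Why: Soft enolisation of the methyl ketone by silyl triflate and amine gives the 2-silyloxy diene with the C1=C2 geometry of 13 retained.

Step 8
Reactants: 15 3-methylfuran-2(5H)-one
Product: 18 4-methoxybenzyl (2Z)-4-(acetyloxy)-2-methylbut-2-enoate, via sodium hydroxy carboxylate 16 (not isolated), via PMB hydroxy ester 17 (not isolated)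
Conditions: NaOH (1.0 equiv), H2O, rt, freeze-drying; 4-MeOC6H4CH2Cl, DMF, rt; Ac2O, pyridine, DMAP (cat.), 0 °C
Reagents that add atoms: sodium hydroxide, [Na+].[OH-]; 4-methoxybenzyl chloride, COc1ccc(CCl)cc1; acetic anhydride, CC(=O)OC(C)=O
Why: Saponification opens the butenolide without touching its cis double bond, the carboxylate is O-alkylated and the hydroxyl is acetylated in the same pot before it can relactonise (ester hydrolysis, carboxylate alkylation, acylation).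

Step 9
Reactants: 18 4-methoxybenzyl (2Z)-4-(acetyloxy)-2-methylbut-2-enoate
Product: 19 (2Z)-4-(acetyloxy)-2-methylbut-2-enoic acid
Conditions: CF3CO2H, anisole, CH2Cl2, 0 °C
Reagents that add atoms: none
Why: Acidolysis cleaves the 4-methoxybenzyl ester through its stabilised benzylic cation, which anisole traps, while the allylic acetate and the Z alkene should be untouched.

Step 10
Reactants: 7 (3E)-1-(TBDPS-oxy)-4-methyl-6-(trimethylsilyl)hex-3-en-5-yn-2-one; 14 (1E)-1,3-bis(TBS-oxy)-2-[2-(TBS-oxy)ethyl]buta-1,3-diene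
Product: 20 2-(TBDPS-oxy)-1-[(1R,2R,6S)-2,4-bis(TBS-oxy)-3-[2-(TBS-oxy)ethyl]-6-methyl-6-[(trimethylsilyl)ethynyl]cyclohex-3-en-1-yl]ethan-1-one
Conditions: (S)-B-(o-tolyl)oxazaborolidine from (S)-α,α-diphenylprolinol (20 mol%), AlBr3 (16 mol%), CH2Cl2, −78 → −40 °C
Reagents that add atoms: none
Why: Proposed new method: the AlBr3-activated oxazaborolidine binds the enone carbonyl of 7 and lowers its LUMO, so that the silyl enol ether terminus C9 of 14 attacks the β-carbon C10 and the oxygenated terminus C6 closes on the α-carbon C5 in a strongly asynchronous [4+2] cycloaddition (at the stepwise limit a Mukaiyama–Michael addition followed by 6-exo-trig closure of the C5 enolate onto the C6 silyloxocarbenium ion). The closest known reaction types are the cationic-oxazaborolidine-catalysed enantioselective Diels–Alder reaction of β-monosubstituted acyclic enones with 2-silyloxy dienes and the aluminium-Lewis-acid-promoted Diels–Alder reaction of β,β-disubstituted enones with silyloxy dienes; their combination on a β-methyl-β-alkynyl enone has not been shown. The six-membered ring closes by intermolecular [4+2] cycloaddition. The C10 quaternary centre and C5 follow from suprafacial addition to the E alkene (methyl cis to the C5 acyl group, alkyne trans), C6 from the endo position of the Lewis-acid-bound ketone relative to the E silyloxy group (C6–O cis to the C5 acyl group), and the absolute sense from the catalyst, which should leave only the Si face of C5 and C10 open. The step needs 1,4- over 1,2- and 1,6-addition and C9-to-C10 regiochemistry, which the β-polarisation of the activated enone, the silyl cap on the alkyne terminus and the matching polarisation of the 1,3-dioxygenated diene should secure.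

Step 11
Reactants: 20 Diels–Alder adduct (ketone)
Product: 21 (1S,2R,6S)-2,4-bis(TBS-oxy)-3-[2-(TBS-oxy)ethyl]-1-[3-(TBDPS-oxy)prop-1-en-2-yl]-6-methyl-6-[(trimethylsilyl)ethynyl]cyclohex-3-ene
Conditions: Zn, CH2Br2, TiCl4 (pre-formed reagent), THF/CH2Cl2, 0 °C → rt
Reagents that add atoms: dibromomethane, BrCBr
Why: Takai–Lombardo methylenation converts the hindered ketone into the 1,1-disubstituted alkene under non-basic conditions, so that C5, which is epimerisable and carries a β-silyloxy group, should keep its configuration.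

Step 12
Reactants: 21 methylene silyl enol ether
Product: 23 (2S,3R,4S,5S)-3-(TBS-oxy)-2-[2-(TBS-oxy)ethyl]-4-[3-(TBDPS-oxy)prop-1-en-2-yl]-5-ethynyl-5-methylcyclohexan-1-one, via C7-epimeric ketone 22 (not isolated)
Conditions: Bu4NF, AcOH, THF, −20 → 0 °C; then DBU (0.2 equiv), CH2Cl2, 0 °C
Reagents that add atoms: none
Why: Buffered fluoride cleaves the silyl enol ether and the alkynyl C–Si bond, fast protonation of the enolate suppresses E1cB loss of the C6 silyloxy group, and the amidine base then equilibrates C7 through the enolate to the isomer with the side chain equatorial and trans to C6–O, because the epimer would place it syn-axial to the C5 substituent.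

Step 13
Reactants: 23 ketone
Product: 24 (1S,2R,3R,4S,5S)-3-(TBS-oxy)-2-[2-(TBS-oxy)ethyl]-4-[3-(TBDPS-oxy)prop-1-en-2-yl]-5-ethynyl-5-methylcyclohexan-1-ol
Conditions: NaBH4, CeCl3·7H2O, MeOH, −78 → −40 °C
Reagents that add atoms: none
Why: Luche reduction delivers hydride along the axial trajectory, which only the slim axial ethynyl group at C10 flanks, and should give the equatorial C8 alcohol trans to the C7 side chain (1,2-reduction under substrate control).

Step 14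
Reactants: 24 ethynyl alcohol
Product: 25 (1S,2R,3R,4S,5R)-3-(TBS-oxy)-2-[2-(TBS-oxy)ethyl]-4-[3-(TBDPS-oxy)prop-1-en-2-yl]-5-ethenyl-5-methylcyclohexan-1-ol
Conditions: H2 (1 atm), Pd/CaCO3 poisoned with Pb(OAc)2, quinoline, EtOAc, rt
Reagents that add atoms: none
Why: Lindlar semi-hydrogenation reduces the terminal alkyne to the vinyl group and should leave the 1,1-disubstituted alkene alone.

Step 15
Reactants: 25 vinyl alcohol; 19 (2Z)-4-(acetyloxy)-2-methylbut-2-enoic acid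
Product: 27 (1S,2R,3R,4S,5R)-3-(TBS-oxy)-2-[2-(TBS-oxy)ethyl]-4-[3-(TBDPS-oxy)prop-1-en-2-yl]-5-ethenyl-5-methylcyclohexyl (2Z)-4-(acetyloxy)-2-methylbut-2-enoate, via mixed anhydride 26 (not isolated)
Conditions: 19, 2,4,6-Cl3C6H2COCl, Et3N, toluene, rt; then 25, DMAP, toluene, 40 °C
Reagents that add atoms: none
Why: Yamaguchi esterification through the mixed anhydride acylates the equatorial C8 alcohol with the preformed Z acid under conditions known to preserve angelate-type Z geometry; no stereocentre is touched.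

Step 16
Reactants: 27 ester
Product: 28 (1S,2R,3R,4S,5R)-3-(TBS-oxy)-2-(2-hydroxyethyl)-4-[3-(TBDPS-oxy)prop-1-en-2-yl]-5-ethenyl-5-methylcyclohexyl (2Z)-4-(acetyloxy)-2-methylbut-2-enoate
Conditions: HF·pyridine, pyridine, THF, 0 °C
Reagents that add atoms: none
Why: Buffered HF·pyridine removes the unhindered primary alkyl TBS ether far faster than the hindered secondary TBS ether or the TBDPS ether (rate-selective desilylation).

Step 17
Reactants: 28 primary alcohol
Product: 29 (1S,2R,3R,4S,5R)-3-(TBS-oxy)-2-(2-oxoethyl)-4-[3-(TBDPS-oxy)prop-1-en-2-yl]-5-ethenyl-5-methylcyclohexyl (2Z)-4-(acetyloxy)-2-methylbut-2-enoate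
Conditions: Dess–Martin periodinane, NaHCO3, CH2Cl2, rt
Reagents that add atoms: none
Why: Dess–Martin oxidation gives the aldehyde under neutral buffered conditions that the esters and silyl ethers tolerate.

Step 18
Reactants: 29 aldehyde
Product: 31 2-[(1R,2R,3S,4R,6S)-6-{[(2Z)-4-(acetyloxy)-2-methylbut-2-enoyl]oxy}-2-(TBS-oxy)-3-[3-(TBDPS-oxy)prop-1-en-2-yl]-4-ethenyl-4-methylcyclohexyl]prop-2-enal, via Mannich base 30 (not isolated)
Conditions: CH2=NMe2+ I−, Et3N, CH2Cl2, rt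
Reagents that add atoms: dimethyl(methylidene)ammonium iodide (Eschenmoser's salt), C=[N+](C)C.[I-]
Why: Mannich reaction of the aldehyde with the iminium salt and in situ β-elimination of dimethylamine installs the exocyclic methylene (α-methylenation) without touching C7.

Step 19
Reactants: 31 enal
Product: 32 2-[(1R,2R,3S,4R,6S)-6-{[(2Z)-4-(acetyloxy)-2-methylbut-2-enoyl]oxy}-2-(TBS-oxy)-3-[3-(TBDPS-oxy)prop-1-en-2-yl]-4-ethenyl-4-methylcyclohexyl]prop-2-enoic acid
Conditions: NaClO2, NaH2PO4, 2-methylbut-2-ene, t-BuOH/H2O, 0 °C → rt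
Reagents that add atoms: sodium chlorite, [Na+].[O-]Cl=O
Why: Pinnick oxidation converts the 2-substituted acrolein into the acrylic acid without migration of the double bond, the alkene scavenger taking up the hypochlorous acid.

Step 20
Reactants: 32 silylated acid
Product: 33 2-[(1S,2R,3S,4R,6S)-6-{[(2Z)-4-(acetyloxy)-2-methylbut-2-enoyl]oxy}-4-ethenyl-2-hydroxy-3-(3-hydroxyprop-1-en-2-yl)-4-methylcyclohexyl]prop-2-enoic acid (CNP0261293.4)
Conditions: Bu4NF, AcOH, THF, 0 °C → rt; work-up at pH 5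
Reagents that add atoms: none
Why: Buffered fluoride cleaves both remaining silyl ethers while the acid is present as its carboxylate, which should prevent lactonisation onto C6–OH and spare the acetate and the Z enoate (desilylation).

Compound list
1 | methyl glycolate | COC(=O)CO | starting material
2 | methyl 2-(TBDPS-oxy)acetate | COC(=O)CO[Si](c1ccccc1)(c1ccccc1)C(C)(C)C | intermediate
3 | 1-propynylmagnesium bromide | CC#C[Mg]Br | starting material
4 | 2-(TBDPS-oxy)-N-methoxy-N-methylacetamide (Weinreb amide) | CON(C)C(=O)CO[Si](c1ccccc1)(c1ccccc1)C(C)(C)C | intermediate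
5 | 1-(TBDPS-oxy)pent-3-yn-2-one | CC#CC(=O)CO[Si](c1ccccc1)(c1ccccc1)C(C)(C)C | intermediate
6 | ethynyltrimethylsilane | C#C[Si](C)(C)C | starting material
7 | (3E)-1-(TBDPS-oxy)-4-methyl-6-(trimethylsilyl)hex-3-en-5-yn-2-one | C[Si](C)(C)C#C/C(C)=C/C(=O)CO[Si](c1ccccc1)(c1ccccc1)C(C)(C)C | intermediate
8 | 5-hydroxypentan-2-one | CC(=O)CCCO | starting material
9 | 5-(TBS-oxy)pentan-2-one | CC(=O)CCCO[Si](C)(C)C(C)(C)C | intermediate
10 | (3Z)-5-(TBS-oxy)-2-(trimethylsilyloxy)pent-2-ene | C/C(O[Si](C)(C)C)=C/CCO[Si](C)(C)C(C)(C)C | intermediate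
11 | lithium (2Z)-5-(TBS-oxy)pent-2-en-2-olate | [Li+].C/C([O-])=C/CCO[Si](C)(C)C(C)(C)C | intermediate
12 | lithium enolate of 3-formyl-5-(TBS-oxy)pentan-2-one (chelated Z form) | [Li+].CC(=O)/C(CCO[Si](C)(C)C(C)(C)C)=C\[O-] | intermediate
13 | (3E)-5-(TBS-oxy)-3-[(TBS-oxy)methylidene]pentan-2-one | CC(=O)/C(CCO[Si](C)(C)C(C)(C)C)=C/O[Si](C)(C)C(C)(C)C | intermediate
14 | (1E)-1,3-bis(TBS-oxy)-2-[2-(TBS-oxy)ethyl]buta-1,3-diene | C=C(O[Si](C)(C)C(C)(C)C)/C(CCO[Si](C)(C)C(C)(C)C)=C/O[Si](C)(C)C(C)(C)C | intermediate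
15 | 3-methylfuran-2(5H)-one | CC1=CCOC1=O | starting material
16 | sodium (2Z)-4-hydroxy-2-methylbut-2-enoate | [Na+].[O-]C(=O)/C(C)=C\CO | intermediate
17 | 4-methoxybenzyl (2Z)-4-hydroxy-2-methylbut-2-enoate | COc1ccc(COC(=O)/C(C)=C\CO)cc1 | intermediate
18 | 4-methoxybenzyl (2Z)-4-(acetyloxy)-2-methylbut-2-enoate | COc1ccc(COC(=O)/C(C)=C\COC(C)=O)cc1 | intermediate
19 | (2Z)-4-(acetyloxy)-2-methylbut-2-enoic acid | OC(=O)/C(C)=C\COC(C)=O | intermediate
20 | 2-(TBDPS-oxy)-1-[(1R,2R,6S)-2,4-bis(TBS-oxy)-3-[2-(TBS-oxy)ethyl]-6-methyl-6-[(trimethylsilyl)ethynyl]cyclohex-3-en-1-yl]ethan-1-one | C[Si](C)(C)C#C[C@@]1(C)CC(O[Si](C)(C)C(C)(C)C)=C(CCO[Si](C)(C)C(C)(C)C)[C@H](O[Si](C)(C)C(C)(C)C)[C@@H]1C(=O)CO[Si](c2ccccc2)(c2ccccc2)C(C)(C)C | intermediate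
21 | (1S,2R,6S)-2,4-bis(TBS-oxy)-3-[2-(TBS-oxy)ethyl]-1-[3-(TBDPS-oxy)prop-1-en-2-yl]-6-methyl-6-[(trimethylsilyl)ethynyl]cyclohex-3-ene | C[Si](C)(C)C#C[C@@]1(C)CC(O[Si](C)(C)C(C)(C)C)=C(CCO[Si](C)(C)C(C)(C)C)[C@H](O[Si](C)(C)C(C)(C)C)[C@@H]1C(=C)CO[Si](c2ccccc2)(c2ccccc2)C(C)(C)C | intermediate
22 | (2R,3R,4S,5S)-3-(TBS-oxy)-2-[2-(TBS-oxy)ethyl]-4-[3-(TBDPS-oxy)prop-1-en-2-yl]-5-ethynyl-5-methylcyclohexan-1-one (C7 epimer of 23) | C#C[C@@]1(C)CC(=O)[C@H](CCO[Si](C)(C)C(C)(C)C)[C@H](O[Si](C)(C)C(C)(C)C)[C@@H]1C(=C)CO[Si](c2ccccc2)(c2ccccc2)C(C)(C)C | intermediate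
23 | (2S,3R,4S,5S)-3-(TBS-oxy)-2-[2-(TBS-oxy)ethyl]-4-[3-(TBDPS-oxy)prop-1-en-2-yl]-5-ethynyl-5-methylcyclohexan-1-one | C#C[C@@]1(C)CC(=O)[C@@H](CCO[Si](C)(C)C(C)(C)C)[C@H](O[Si](C)(C)C(C)(C)C)[C@@H]1C(=C)CO[Si](c2ccccc2)(c2ccccc2)C(C)(C)C | intermediate
24 | (1S,2R,3R,4S,5S)-3-(TBS-oxy)-2-[2-(TBS-oxy)ethyl]-4-[3-(TBDPS-oxy)prop-1-en-2-yl]-5-ethynyl-5-methylcyclohexan-1-ol | C#C[C@@]1(C)C[C@H](O)[C@@H](CCO[Si](C)(C)C(C)(C)C)[C@H](O[Si](C)(C)C(C)(C)C)[C@@H]1C(=C)CO[Si](c2ccccc2)(c2ccccc2)C(C)(C)C | intermediate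
25 | (1S,2R,3R,4S,5R)-3-(TBS-oxy)-2-[2-(TBS-oxy)ethyl]-4-[3-(TBDPS-oxy)prop-1-en-2-yl]-5-ethenyl-5-methylcyclohexan-1-ol | C=C[C@@]1(C)C[C@H](O)[C@@H](CCO[Si](C)(C)C(C)(C)C)[C@H](O[Si](C)(C)C(C)(C)C)[C@@H]1C(=C)CO[Si](c2ccccc2)(c2ccccc2)C(C)(C)C | intermediate
26 | (2Z)-4-(acetyloxy)-2-methylbut-2-enoic 2,4,6-trichlorobenzoic anhydride | O=C(OC(=O)c1c(Cl)cc(Cl)cc1Cl)/C(C)=C\COC(C)=O | intermediate
27 | (1S,2R,3R,4S,5R)-3-(TBS-oxy)-2-[2-(TBS-oxy)ethyl]-4-[3-(TBDPS-oxy)prop-1-en-2-yl]-5-ethenyl-5-methylcyclohexyl (2Z)-4-(acetyloxy)-2-methylbut-2-enoate | C=C[C@@]1(C)C[C@H](OC(=O)/C(C)=C\COC(C)=O)[C@@H](CCO[Si](C)(C)C(C)(C)C)[C@H](O[Si](C)(C)C(C)(C)C)[C@@H]1C(=C)CO[Si](c2ccccc2)(c2ccccc2)C(C)(C)C | intermediate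
28 | (1S,2R,3R,4S,5R)-3-(TBS-oxy)-2-(2-hydroxyethyl)-4-[3-(TBDPS-oxy)prop-1-en-2-yl]-5-ethenyl-5-methylcyclohexyl (2Z)-4-(acetyloxy)-2-methylbut-2-enoate | C=C[C@@]1(C)C[C@H](OC(=O)/C(C)=C\COC(C)=O)[C@@H](CCO)[C@H](O[Si](C)(C)C(C)(C)C)[C@@H]1C(=C)CO[Si](c2ccccc2)(c2ccccc2)C(C)(C)C | intermediate
29 | (1S,2R,3R,4S,5R)-3-(TBS-oxy)-2-(2-oxoethyl)-4-[3-(TBDPS-oxy)prop-1-en-2-yl]-5-ethenyl-5-methylcyclohexyl (2Z)-4-(acetyloxy)-2-methylbut-2-enoate | C=C[C@@]1(C)C[C@H](OC(=O)/C(C)=C\COC(C)=O)[C@@H](CC=O)[C@H](O[Si](C)(C)C(C)(C)C)[C@@H]1C(=C)CO[Si](c2ccccc2)(c2ccccc2)C(C)(C)C | intermediate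
30 | (1S,2R,3R,4S,5R)-3-(TBS-oxy)-2-[1-(dimethylamino)-3-oxopropan-2-yl]-4-[3-(TBDPS-oxy)prop-1-en-2-yl]-5-ethenyl-5-methylcyclohexyl (2Z)-4-(acetyloxy)-2-methylbut-2-enoate (Mannich base, both C11 epimers) | C=C[C@@]1(C)C[C@H](OC(=O)/C(C)=C\COC(C)=O)[C@@H](C(CN(C)C)C=O)[C@H](O[Si](C)(C)C(C)(C)C)[C@@H]1C(=C)CO[Si](c2ccccc2)(c2ccccc2)C(C)(C)C | intermediate
31 | 2-[(1R,2R,3S,4R,6S)-6-{[(2Z)-4-(acetyloxy)-2-methylbut-2-enoyl]oxy}-2-(TBS-oxy)-3-[3-(TBDPS-oxy)prop-1-en-2-yl]-4-ethenyl-4-methylcyclohexyl]prop-2-enal | C=C[C@@]1(C)C[C@H](OC(=O)/C(C)=C\COC(C)=O)[C@@H](C(=C)C=O)[C@H](O[Si](C)(C)C(C)(C)C)[C@@H]1C(=C)CO[Si](c2ccccc2)(c2ccccc2)C(C)(C)C | intermediate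
32 | 2-[(1R,2R,3S,4R,6S)-6-{[(2Z)-4-(acetyloxy)-2-methylbut-2-enoyl]oxy}-2-(TBS-oxy)-3-[3-(TBDPS-oxy)prop-1-en-2-yl]-4-ethenyl-4-methylcyclohexyl]prop-2-enoic acid | C=C[C@@]1(C)C[C@H](OC(=O)/C(C)=C\COC(C)=O)[C@@H](C(=C)C(=O)O)[C@H](O[Si](C)(C)C(C)(C)C)[C@@H]1C(=C)CO[Si](c2ccccc2)(c2ccccc2)C(C)(C)C | intermediate
33 | 2-[(1S,2R,3S,4R,6S)-6-{[(2Z)-4-(acetyloxy)-2-methylbut-2-enoyl]oxy}-4-ethenyl-2-hydroxy-3-(3-hydroxyprop-1-en-2-yl)-4-methylcyclohexyl]prop-2-enoic acid | C=C[C@@]1(C)C[C@H](OC(=O)/C(C)=C\COC(C)=O)[C@@H](C(=C)C(=O)O)[C@H](O)[C@@H]1C(=C)CO | target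

Total step count: 20. Longest linear sequence: 15 steps (steps 4–7, then 10–20).

Steps most likely to fail

Step 10 (Proposed new method). The hindered β,β-disubstituted enone may add too slowly under the chiral Lewis acid, stop at the open Mukaiyama–Michael stage, or close with poor facial or endo control. Fallback: from 7 and 14 the cycloaddition is run as a racemic Diels–Alder reaction under the mixed aluminium Lewis acid AlBr3/AlMe3 (10:1, toluene/CH2Cl2, −5 °C), a system known for hindered silyloxy diene/β,β-disubstituted enone pairs, to give the racemic adduct F1. Takai–Lombardo methylenation as in step 11 then gives the racemic methylene compound F2, whose enantiomers are separated by preparative HPLC on a chiral stationary phase; the route is rejoined at 21.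

Step 13. Hydride may arrive along the equatorial trajectory and give the axial C8 alcohol. Fallback: from 23, reduction with LiBH(s-Bu)3 (THF, −78 °C), which attacks equatorially by design, gives the C8-epimeric alcohol F3. Mitsunobu inversion (PPh3, DIAD, 4-nitrobenzoic acid, THF) turns it into the 4-nitrobenzoate of the required C8 configuration F4, and methanolysis (K2CO3, MeOH) rejoins the route at 24.

Step 15. Acylation of the flanked C8 alcohol may be slow enough for the activated Z acid to isomerise to the E acid or to decompose. Fallback: from 25, acylation with 2-[bis(2,2,2-trifluoroethoxy)phosphoryl]propanoic acid (DCC, DMAP, CH2Cl2) gives the phosphonopropanoate F5, on which the Z alkene is built by Still–Gennari olefination with 2-oxoethyl acetate (KN(SiMe3)2, 18-crown-6, THF, −78 °C); the route is rejoined at 27.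

Further compounds
F1 | step 10 | racemic 20 (1:1 mixture of 20 and its enantiomer) | C[Si](C)(C)C#C[C@@]1(C)CC(O[Si](C)(C)C(C)(C)C)=C(CCO[Si](C)(C)C(C)(C)C)[C@H](O[Si](C)(C)C(C)(C)C)[C@@H]1C(=O)CO[Si](c2ccccc2)(c2ccccc2)C(C)(C)C.C[Si](C)(C)C#C[C@]1(C)CC(O[Si](C)(C)C(C)(C)C)=C(CCO[Si](C)(C)C(C)(C)C)[C@@H](O[Si](C)(C)C(C)(C)C)[C@H]1C(=O)CO[Si](c2ccccc2)(c2ccccc2)C(C)(C)C
F2 | step 10 | racemic 21 (1:1 mixture of 21 and its enantiomer) | C[Si](C)(C)C#C[C@@]1(C)CC(O[Si](C)(C)C(C)(C)C)=C(CCO[Si](C)(C)C(C)(C)C)[C@H](O[Si](C)(C)C(C)(C)C)[C@@H]1C(=C)CO[Si](c2ccccc2)(c2ccccc2)C(C)(C)C.C[Si](C)(C)C#C[C@]1(C)CC(O[Si](C)(C)C(C)(C)C)=C(CCO[Si](C)(C)C(C)(C)C)[C@@H](O[Si](C)(C)C(C)(C)C)[C@H]1C(=C)CO[Si](c2ccccc2)(c2ccccc2)C(C)(C)C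
F3 | step 13 | (1R,2R,3R,4S,5S)-3-(TBS-oxy)-2-[2-(TBS-oxy)ethyl]-4-[3-(TBDPS-oxy)prop-1-en-2-yl]-5-ethynyl-5-methylcyclohexan-1-ol (C8 epimer of 24) | C#C[C@@]1(C)C[C@@H](O)[C@@H](CCO[Si](C)(C)C(C)(C)C)[C@H](O[Si](C)(C)C(C)(C)C)[C@@H]1C(=C)CO[Si](c2ccccc2)(c2ccccc2)C(C)(C)C
F4 | step 13 | (1S,2R,3R,4S,5S)-3-(TBS-oxy)-2-[2-(TBS-oxy)ethyl]-4-[3-(TBDPS-oxy)prop-1-en-2-yl]-5-ethynyl-5-methylcyclohexyl 4-nitrobenzoate | C#C[C@@]1(C)C[C@H](OC(=O)c2ccc(cc2)[N+](=O)[O-])[C@@H](CCO[Si](C)(C)C(C)(C)C)[C@H](O[Si](C)(C)C(C)(C)C)[C@@H]1C(=C)CO[Si](c3ccccc3)(c3ccccc3)C(C)(C)C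
F5 | step 15 | (1S,2R,3R,4S,5R)-3-(TBS-oxy)-2-[2-(TBS-oxy)ethyl]-4-[3-(TBDPS-oxy)prop-1-en-2-yl]-5-ethenyl-5-methylcyclohexyl 2-[bis(2,2,2-trifluoroethoxy)phosphoryl]propanoate | C=C[C@@]1(C)C[C@H](OC(=O)C(C)P(=O)(OCC(F)(F)F)OCC(F)(F)F)[C@@H](CCO[Si](C)(C)C(C)(C)C)[C@H](O[Si](C)(C)C(C)(C)C)[C@@H]1C(=C)CO[Si](c2ccccc2)(c2ccccc2)C(C)(C)C
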